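(The numbers in the tables come from a simulation with made-up constants, and the scatter is random.)

The easy step comes first: in each reading of Sunday's run I divide left-handed product by right-handed product, and time drops out.

| flask | left-handed substrate | right-handed substrate | reagent | free catalyst | precatalyst | added ligand | remark | time |
|---|---|---|---|---|---|---|---|---|
| Sunday's | 1 mM | 1 mM | 2.2 mM | 25 µM | 10 µM | 16 µM | run made earlier |  |
| flask | 1.0 mM | 1.0 mM | 2.20 mM | 25 µM | 10 µM | 32 µM |  | 3.0 min |

- Sunday's (time / s: left-handed product / %, right-handed product / %): 10.0: 20, 9; 15.0: 27, 11; 40.0: 44, 20

(each reading ± 2 percentage points)

- free catalyst is single-handed; left-handed substrate and right-handed substrate are mirror images of each other, charged as a racemate, each of them at the stated concentration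
- an excess is the difference of the two amounts in percent of their sum
- an excess is below zero if the other one leads
- no earlier run changes the charge of added ligand; that part of a forecast is a guess

* left-handed product and right-handed product together, in percent of the left-handed substrate and right-handed substrate charged together, at 3.0 min
* excess of left-handed product over right-handed product in the product at 3.0 min
* whether the exchange between left-handed substrate and right-handed substrate keeps pace with the reaction: how far the product's excess at 3.0 min gets from its value without exchange to its value with instant exchange (above 80% keeps pace, below 20% hardly takes part, else lags behind)

Summed over the readings of Sunday's run, the two products give 2.27: this is the product ratio.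

Now I turn the question round: what must Sunday's readings show if the exchange hardly takes part? Each hand then has its own pool, and if each reacts in proportion to its pool, the momentary ratio is the selectivity factor times left pool over right pool. At 40.0 s those pools would stand at 6.00% and 30.0% of the charge, a smaller left pool. Taking 2.27 as the factor, the momentary ratio would be 0.455, so the right-handed product would be forming faster. The ratio of the amounts read is 2.22 at 10.0 s and 2.20 at 40.0 s, and the ratio of what formed between 15.0 s and 40.0 s reads 1.89. With a scatter of 2 percentage points this is a leaning, not a proof.

I therefore reckon that the exchange keeps pace and the ratio holds in this flask, which gives an excess of 38.9%. That the ligand, at twice Sunday's charge, leaves the ratio alone is a guess.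

The forecast gives 95% together, an excess of 5%, and says the exchange hardly takes part: “Exchange is therefore slow”. On the excess and the exchange we differ.

This flask gives 89.6% together, an excess of 41.4%, and the exchange keeps pace, 92% of the way from the value without exchange to the value with instant exchange. At 3.00 min left-handed product in this flask stands at 63.3% of the two substrates charged, past the half charged as left-handed substrate. The product ratio there is 2.41, against 2.27 from Sunday's run.

    reagent + free catalyst + left-handed substrate → free catalyst + left-handed product (k = 1.20 × 10⁶ M⁻² s⁻¹)
    reagent + free catalyst + right-handed substrate → free catalyst + right-handed product (k = 4.70 × 10⁵ M⁻² s⁻¹)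
    left-handed substrate + racemization catalyst ⇌ right-handed substrate + racemization catalyst, rate k3*[racemization catalyst]*[left-handed substrate] forward; the back reaction follows from the equilibrium constant (k = 25000 M⁻¹ s⁻¹)
    2 racemization catalyst ⇌ resting dimer, settled at all times (K = 52000 M⁻¹)
    precatalyst ⇌ racemization catalyst (K = 43.0, k = 0.280 s⁻¹)
    free catalyst + added ligand ⇌ idle complex, settled at all times (K = 11000 M⁻¹)

In the neighbour charged with 0.55 mM of reagent, one reagent per substrate allows 27.5% together, and 2.27 splits that into 19.1% left-handed product at an excess of 38.9%. The neighbour gives 27.2% together, 19.5% left-handed product and an excess of 43.2%, with 1.07% of its reagent left.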